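**Strategy**

The plan rests on disconnecting the C4–C18 bond of ring A. The C18 methyl on C4 and the C6 hydroxyl of ring B sit on the same face and are linked through C5 of the C5=C10 alkene, so the methyl carbon can be delivered from the C6 oxygen on a temporary silicon tether. In one operation the ester dienolate of a 1,4-dihydrobenzoate displaces bromide from an O6-bound (bromomethyl)dimethylsilyl group. This forms C4–C18, the quaternary C4 stereocentre and a six-membered siloxane ring that is later cleaved to CH3 and OH. The precursor is a Birch-derived methyl 1,4-dihydrobenzoate (C4 ester, C3 enol ether) carrying the C8/C9 stereocentres, a C9 allyl group and the C6 silyl ether.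

Key step: step 11

Remark: halimane numbering is used for all intermediates and the top face is the face of the C6 oxygen; because an aromatic C6 hydroxy C4 ester lactonises at once and a protected benzylic oxygen would be expelled under dissolving-metal conditions, C19 and O6 are stored as the peri-lactone and ring A is reduced as the alkoxide–carboxylate.

**Route**

Step 1
Reactants: 1 7-methoxy-1-tetralone
Product: 2 (S)-7-methoxy-1,2,3,4-tetrahydronaphthalen-1-ol
Conditions: RuCl[(S,S)-TsDPEN](p-cymene) (0.5 mol%), HCO2H/Et3N (5:2), 30 °C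
Reagents that add atoms: none
Why: Noyori–Ikariya asymmetric transfer hydrogenation of an aryl ketone, in which the (S,S)-catalyst should deliver hydride to the face that gives the (S)-carbinol; this sets C6 and anchors the absolute configuration of the route.

Step 2
Reactants: 2 (S)-7-methoxy-1,2,3,4-tetrahydronaphthalen-1-ol
Product: 3 triisopropylsilyl ether of 2
Conditions: TIPSOTf, 2,6-lutidine, CH2Cl2, 0 °C
Reagents that add atoms: triisopropylsilyl trifluoromethanesulfonate, CC(C)[Si](OS(=O)(=O)C(F)(F)F)(C(C)C)C(C)C
Why: Standard silyl triflate protection of a secondary alcohol; the bulky ether should survive the oxidation, enolate, Grignard and Lewis acid steps and bias the later methylation.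

Step 3
Reactants: 3 triisopropylsilyl ether
Product: 4 (S)-6-methoxy-4-(triisopropylsilyloxy)-3,4-dihydronaphthalen-1(2H)-one
Conditions: DDQ (2.5 equiv), AcOH/H2O, rt
Reagents that add atoms: water, O
Why: DDQ benzylic oxidation, in which hydride abstraction should occur only at the methylene para to the methoxy group (C9), the cation being trapped by water and oxidised on to the ketone while the C6–H, meta to the donor, is untouched.

Step 4
Reactants: 4 silyloxy tetralone
Product: 5 (2S,4S)-6-methoxy-2-methyl-4-(triisopropylsilyloxy)-3,4-dihydronaphthalen-1(2H)-one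
Conditions: LiN(i-Pr)2 (LDA), THF, −78 °C; MeI, −78 to −40 °C
Reagents that add atoms: iodomethane, CI
Why: Kinetic enolate alkylation in which methyl iodide should enter C8 on the face opposite the C6 silyloxy group (avoiding a 1,3-diaxial contact) to set the 6,8-trans relationship; the trans ketone is also expected to be the more stable epimer, so a cis fraction can be equilibrated with base.

Step 5
Reactants: 5 trans-2-methyl tetralone
Product: 6 tertiary benzylic alcohol (both C9 epimers)
Conditions: MeMgBr, CeCl3, THF, −78 to 0 °C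
Reagents that add atoms: methylmagnesium bromide, C[Mg]Br
Why: Organocerium-promoted Grignard 1,2-addition to a hindered enolisable aryl ketone; the configuration of the new carbinol carbon is irrelevant because C9 is ionised in the next step.

Step 6
Reactants: 6 tertiary benzylic alcohol; 7 allyltrimethylsilane
Product: 8 (1S,3S,4R)-4-allyl-7-methoxy-3,4-dimethyl-1-(triisopropylsilyloxy)-1,2,3,4-tetrahydronaphthalene
Conditions: BF3·OEt2, CH2Cl2, −78 °C
Reagents that add atoms: allyltrimethylsilane (7), C=CC[Si](C)(C)C
Why: Hosomi–Sakurai-type SN1 allylation in which BF3 ionises the alcohol to a benzylic cation stabilised by the para methoxy group, allylic 1,2-strain with the C9 methyl holds the C8 methyl pseudoaxial, and the allylsilane attacks anti to it, so that the quaternary C9 forms with C20 cis to C17.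

Step 7
Reactants: 8 allylated silyl ether
Product: 9 (1S,3S,4R)-4-allyl-7-methoxy-3,4-dimethyl-1,2,3,4-tetrahydronaphthalen-1-ol
Conditions: Bu4NF, THF, rt
Reagents that add atoms: none
Why: Fluoride cleavage of the silyl ether frees the C6 hydroxyl, which is needed as a directing group in the next step.

Step 8
Reactants: 9 benzylic alcohol
Product: 11 peri-lactone joining C19 to the C6 oxygen, via hydroxy acid 10 (not isolated)
Conditions: n-BuLi (2.5 equiv), TMEDA, Et2O/hexane, 0 °C to rt; CO2, −78 °C; then 2 M HCl, rt
Reagents that add atoms: carbon dioxide, O=C=O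
Why: Directed ortho-metalation in which the C6 lithium alkoxide and the C3 methoxy group cooperate to place lithium at C4, the only position ortho to both; carboxylation and acid then close the five-membered peri-lactone spontaneously.

Step 9
Reactants: 11 peri-lactone
Product: 14 methyl 1,4-dihydrobenzoate with free C6 hydroxyl (C4 epimers), via lithium hydroxy carboxylate 12 (not isolated), via lithium dihydro carboxylate 13 (not isolated)
Conditions: LiOH·H2O, THF/H2O, 50 °C, evaporate to dryness; Li, NH3(l)/THF, −78 °C; isoprene, then NH4Cl; evaporate; MeI, NaHCO3, DMF, 0 °C to rt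
Reagents that add atoms: lithium hydroxide, [Li+].[OH-]; iodomethane, CI
Why: Saponification gives an alkoxide–carboxylate whose benzylic oxygen is a non-leaving alkoxide, Birch reduction of the benzoate salt places the new sp3 centres at C4 and C1, α-protonation with NH4Cl after excess lithium is destroyed gives the 1,4-diene (the C4 configuration is erased later), and carboxylate alkylation under bicarbonate avoids the acid that would hydrolyse the enol ether.

Step 10
Reactants: 14 hydroxy 1,4-dihydrobenzoate; 15 (bromomethyl)chlorodimethylsilane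
Product: 16 C6 (bromomethyl)dimethylsilyl ether of 14
Conditions: imidazole, CH2Cl2, 0 °C
Reagents that add atoms: (bromomethyl)chlorodimethylsilane (15), C[Si](C)(Cl)CBr
Why: Imidazole-mediated silylation of the allylic C6 alcohol, the usual way to make (bromomethyl)dimethylsilyl ethers, under conditions too mild to enolise the ester.

Step 11
Reactants: 16 (bromomethyl)dimethylsilyl ether
Product: 17 siloxane-bridged diene ester with quaternary C4
Conditions: LiN(i-Pr)2 (LDA, 1.2 equiv), THF (0.02 M), −78 °C; DMPU; −78 to 0 °C
Reagents that add atoms: none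
Why: Proposed new method: LDA removes the doubly allylic, ester-activated C4–H to give a cross-conjugated ester dienolate that is planar at C4, and this carbon displaces bromide from the silicon-bound CH2Br in an intramolecular SN2 reaction; the closest known reactions are the deprotonation–alkylation of 1,4-dihydrobenzoates (Birch reduction–alkylation chemistry), intermolecular enolate alkylation by α-halomethylsilanes, and the radical cyclisation of (bromomethyl)dimethylsilyl ethers followed by protodesilylation. The six-membered 1-oxa-2-silacyclohexane ring (C4, C18, Si, O, C6, C5) closes in the 6-exo-tet mode. The new quaternary stereocentre C4 is controlled by the tether, because the electrophilic carbon hangs two atoms from O6 and can reach only the face of C4 that carries O6, so C18 ends syn to the C6 oxygen and the ester carbon C19 anti, as the target requires. The step needs facial selectivity at C4 and C-alkylation at C4 in preference to O- or γ-alkylation: O-alkylation would require an eight-membered ring, and attack through C10 would build a quaternary centre next to quaternary C9, so α-attack should prevail. The α-silyl bromide is an activated SN2 electrophile, DMPU loosens the lithium enolate, and dilution suppresses intermolecular alkylation.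

Step 12
Reactants: 17 siloxane-bridged diene ester
Product: 18 methyl ester with C18 methyl and free C6 hydroxyl
Conditions: Bu4NF (5 equiv), DMF, 70 °C
Reagents that add atoms: none
Why: Fluoride-induced protodesilylation of a cyclic alkoxysilane, in which fluoride opens the Si–O bond and the pentacoordinate silicon species is protonolysed at the neopentyl C18–Si bond by the water of the reagent; this unveils the C18 methyl and the C6 hydroxyl without touching the quaternary C4.

Step 13
Reactants: 18 hydroxy ester
Product: 19 C6 tert-butyldimethylsilyl ether of 18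
Conditions: TBSOTf, 2,6-lutidine, CH2Cl2, −78 to 0 °C
Reagents that add atoms: tert-butyldimethylsilyl trifluoromethanesulfonate, CC(C)(C)[Si](C)(C)OS(=O)(=O)C(F)(F)F
Why: Silyl triflate protection of the hindered allylic alcohol, so that C19 can be acylated and the side chain iodinated and metalated without a competing hydroxyl.

Step 14
Reactants: 19 silyl-protected ester
Product: 20 C19 primary alcohol
Conditions: LiAlH4, THF, 0 °C to rt
Reagents that add atoms: none
Why: Hydride reduction of the neopentyl methyl ester to the primary alcohol; the enol ether, the alkenes and the silyl ether are inert.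

Step 15
Reactants: 21 3-(4-hydroxyphenyl)propanoic acid
Product: 23 3-[4-(tert-butyldimethylsilyloxy)phenyl]propanoic acid, via bis-silyl derivative 22 (not isolated)
Conditions: TBSCl, imidazole, DMF, rt; then AcOH/THF/H2O, rt
Reagents that add atoms: tert-butyldimethylsilyl chloride, CC(C)(C)[Si](C)(C)Cl
Why: Per-silylation followed by selective hydrolysis of the labile silyl ester leaves the phenol protected and the acid free.

Step 16
Reactants: 20 C19 primary alcohol; 23 silyl-protected acid
Product: 24 C19 ester of 20 with acid 23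
Conditions: EDC·HCl, DMAP, CH2Cl2, 0 °C to rt
Reagents that add atoms: 3-[4-(tert-butyldimethylsilyloxy)phenyl]propanoic acid (23), OC(=O)CCc1ccc(O[Si](C)(C)C(C)(C)C)cc1
Why: Steglich esterification of the only free hydroxyl, done before the ketone is unveiled so that no free β-hydroxy ketone is ever present.

Step 17
Reactants: 24 enol ether ester
Product: 25 C3 ketone
Conditions: oxalic acid, THF/H2O, rt
Reagents that add atoms: water, O
Why: Mild acid hydrolysis of the methyl enol ether gives the C3 ketone, and because C4 is quaternary the C5=C10 alkene cannot move into conjugation.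

Step 18
Reactants: 25 C3 ketone with allyl group
Product: 27 C12 primary alcohol, via C12 aldehyde 26 (not isolated)
Conditions: OsO4 (2 mol%), NaIO4, 2,6-lutidine, dioxane/H2O, rt; then NaBH4, MeOH, −40 °C
Reagents that add atoms: osmium tetroxide, O=[Os](=O)(=O)=O; sodium periodate, [Na+].[O-]I(=O)(=O)=O
Why: Lemieux–Johnson oxidation should cleave only the monosubstituted alkene, the C5=C10 bond being shielded by two quaternary carbons, and borohydride at low temperature should reduce the aldehyde in preference to the hindered α-quaternary ketone.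

Step 19
Reactants: 27 C12 primary alcohol
Product: 28 C12 primary iodide
Conditions: I2, PPh3, imidazole, CH2Cl2, 0 °C to rt
Reagents that add atoms: iodine, II
Why: Appel iodination of the unhindered primary alcohol under neutral conditions.

Step 20
Reactants: 28 C12 primary iodide; 29 4-bromofuran-2(5H)-one
Product: 31 bis-silyl ether of the target, via alkylzinc iodide 30 (not isolated)
Conditions: Zn dust, LiCl, THF, 40 °C; then 29, Pd(PPh3)4 (5 mol%), THF, rt to 45 °C
Reagents that add atoms: 4-bromofuran-2(5H)-one (29), BrC1=CC(=O)OC1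
Why: Negishi coupling in which zinc insertion gives a primary alkylzinc iodide that tolerates the ketone and the esters, and palladium-catalysed coupling with the β-bromo butenolide forms the C12–C13 bond under neutral conditions.

Step 21
Reactants: 31 bis-silyl ether of the target
Product: 32 CNP0301014.1
Conditions: HF·pyridine, pyridine/THF, 0 °C to rt
Reagents that add atoms: none
Why: Buffered fluoride desilylation removes the phenolic and the C6 silyl ethers together under conditions that spare the butenolide, the ester and the β,γ-unsaturated ketone.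

**Compound list**

1 | 7-methoxy-3,4-dihydronaphthalen-1(2H)-one (7-methoxy-1-tetralone) | O=C1CCCc2ccc(OC)cc21 | starting material
2 | (S)-7-methoxy-1,2,3,4-tetrahydronaphthalen-1-ol (carbinol carbon = C6) | C1CC[C@H](O)c2cc(OC)ccc12 | intermediate
3 | (S)-7-methoxy-1-(triisopropylsilyloxy)-1,2,3,4-tetrahydronaphthalene | C1CC[C@H](O[Si](C(C)C)(C(C)C)C(C)C)c2cc(OC)ccc12 | intermediate
4 | (S)-6-methoxy-4-(triisopropylsilyloxy)-3,4-dihydronaphthalen-1(2H)-one (carbonyl = C9) | O=C1CC[C@H](O[Si](C(C)C)(C(C)C)C(C)C)c2cc(OC)ccc12 | intermediate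
5 | (2S,4S)-6-methoxy-2-methyl-4-(triisopropylsilyloxy)-3,4-dihydronaphthalen-1(2H)-one (C8 methyl trans to the C6 silyloxy group) | C[C@H]1C[C@H](O[Si](C(C)C)(C(C)C)C(C)C)c2cc(OC)ccc2C1=O | intermediate
6 | (2S,4S)-6-methoxy-1,2-dimethyl-4-(triisopropylsilyloxy)-1,2,3,4-tetrahydronaphthalen-1-ol, both epimers at the carbinol carbon C9 | C[C@H]1C[C@H](O[Si](C(C)C)(C(C)C)C(C)C)c2cc(OC)ccc2C1(C)O | intermediate
7 | allyltrimethylsilane | C=CC[Si](C)(C)C | starting material
8 | (1S,3S,4R)-4-allyl-7-methoxy-3,4-dimethyl-1-(triisopropylsilyloxy)-1,2,3,4-tetrahydronaphthalene (halimane 6S,8S,9R; silyloxy and allyl on the top face, C17 and C20 on the bottom face) | C[C@H]1C[C@H](O[Si](C(C)C)(C(C)C)C(C)C)c2cc(OC)ccc2[C@]1(C)CC=C | intermediate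
9 | (1S,3S,4R)-4-allyl-7-methoxy-3,4-dimethyl-1,2,3,4-tetrahydronaphthalen-1-ol | C[C@H]1C[C@H](O)c2cc(OC)ccc2[C@]1(C)CC=C | intermediate
10 | (6S,8S,9R)-9-allyl-6-hydroxy-3-methoxy-8,9-dimethyl-6,7,8,9-tetrahydronaphthalene-4-carboxylic acid (halimane numbering) | C[C@H]1C[C@H](O)c2c(C(=O)O)c(OC)ccc2[C@]1(C)CC=C | intermediate
11 | peri-lactone of 10 (five-membered lactone C19(=O)–O–C6 fused across C4, C5 and C6 of the aromatic ring A; 6S,8S,9R) | C[C@H]1C[C@@H]2OC(=O)c3c(OC)ccc(c32)[C@]1(C)CC=C | intermediate
12 | lithium salt of hydroxy acid 10 | C[C@H]1C[C@H](O)c2c(C(=O)[O-])c(OC)ccc2[C@]1(C)CC=C.[Li+] | intermediate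
13 | lithium (6S,8S,9R)-9-allyl-6-hydroxy-3-methoxy-8,9-dimethyl-1,4,6,7,8,9-hexahydronaphthalene-4-carboxylate (2,3- and 5,10-double bonds; C4 epimers) | C[C@H]1C[C@H](O)C2=C(CC=C(OC)C2C(=O)[O-])[C@]1(C)CC=C.[Li+] | intermediate
14 | methyl ester of 13 with free C6 hydroxyl (1,4-dihydrobenzoate; formed as C4 epimers, the epimer with the ester anti to O6 is drawn) | C[C@H]1C[C@H](O)C2=C(CC=C(OC)[C@@H]2C(=O)OC)[C@]1(C)CC=C | intermediate
15 | (bromomethyl)chlorodimethylsilane | C[Si](C)(Cl)CBr | starting material
16 | C6 (bromomethyl)dimethylsilyl ether of 14 (key-step precursor) | C[C@H]1C[C@H](O[Si](C)(C)CBr)C2=C(CC=C(OC)[C@@H]2C(=O)OC)[C@]1(C)CC=C | intermediate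
17 | siloxane-bridged diene ester: C4 quaternary, C18H2–SiMe2–O–C6 ring on the top face, CO2Me on the bottom face | C[C@H]1C[C@@H]2O[Si](C)(C)C[C@]3(C(=O)OC)C(OC)=CCC(=C32)[C@]1(C)CC=C | intermediate
18 | methyl ester with C18 methyl syn to the free C6 hydroxyl, C3 methyl enol ether, C9 allyl | C[C@H]1C[C@H](O)C2=C(CC=C(OC)[C@]2(C)C(=O)OC)[C@]1(C)CC=C | intermediate
19 | C6 tert-butyldimethylsilyl ether of 18 | C[C@H]1C[C@H](O[Si](C)(C)C(C)(C)C)C2=C(CC=C(OC)[C@]2(C)C(=O)OC)[C@]1(C)CC=C | intermediate
20 | C19 primary alcohol (C6 silyl ether, C3 enol ether, C9 allyl) | C[C@H]1C[C@H](O[Si](C)(C)C(C)(C)C)C2=C(CC=C(OC)[C@]2(C)CO)[C@]1(C)CC=C | intermediate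
21 | 3-(4-hydroxyphenyl)propanoic acid | OC(=O)CCc1ccc(O)cc1 | starting material
22 | tert-butyldimethylsilyl 3-[4-(tert-butyldimethylsilyloxy)phenyl]propanoate | CC(C)(C)[Si](C)(C)OC(=O)CCc1ccc(O[Si](C)(C)C(C)(C)C)cc1 | intermediate
23 | 3-[4-(tert-butyldimethylsilyloxy)phenyl]propanoic acid | OC(=O)CCc1ccc(O[Si](C)(C)C(C)(C)C)cc1 | intermediate
24 | C19 ester of 20 with acid 23 (C3 enol ether, C9 allyl) | C[C@H]1C[C@H](O[Si](C)(C)C(C)(C)C)C2=C(CC=C(OC)[C@]2(C)COC(=O)CCc2ccc(O[Si](C)(C)C(C)(C)C)cc2)[C@]1(C)CC=C | intermediate
25 | C3 ketone from 24 (C5=C10 alkene, C9 allyl) | C[C@H]1C[C@H](O[Si](C)(C)C(C)(C)C)C2=C(CCC(=O)[C@]2(C)COC(=O)CCc2ccc(O[Si](C)(C)C(C)(C)C)cc2)[C@]1(C)CC=C | intermediate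
26 | C12 aldehyde (C9–CH2–CHO) | C[C@H]1C[C@H](O[Si](C)(C)C(C)(C)C)C2=C(CCC(=O)[C@]2(C)COC(=O)CCc2ccc(O[Si](C)(C)C(C)(C)C)cc2)[C@]1(C)CC=O | intermediate
27 | C12 primary alcohol (C9–CH2–CH2–OH) | C[C@H]1C[C@H](O[Si](C)(C)C(C)(C)C)C2=C(CCC(=O)[C@]2(C)COC(=O)CCc2ccc(O[Si](C)(C)C(C)(C)C)cc2)[C@]1(C)CCO | intermediate
28 | C12 primary iodide | C[C@H]1C[C@H](O[Si](C)(C)C(C)(C)C)C2=C(CCC(=O)[C@]2(C)COC(=O)CCc2ccc(O[Si](C)(C)C(C)(C)C)cc2)[C@]1(C)CCI | intermediate
29 | 4-bromofuran-2(5H)-one | BrC1=CC(=O)OC1 | starting material
30 | C12 alkylzinc iodide | C[C@H]1C[C@H](O[Si](C)(C)C(C)(C)C)C2=C(CCC(=O)[C@]2(C)COC(=O)CCc2ccc(O[Si](C)(C)C(C)(C)C)cc2)[C@]1(C)CC[Zn]I | intermediate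
31 | bis(tert-butyldimethylsilyl) ether of the target (C6–O and phenol protected) | C[C@H]1C[C@H](O[Si](C)(C)C(C)(C)C)C2=C(CCC(=O)[C@]2(C)COC(=O)CCc2ccc(O[Si](C)(C)C(C)(C)C)cc2)[C@]1(C)CCC1=CC(=O)OC1 | intermediate
32 | CNP0301014.1 (4S,6S,8S,9R) | C[C@H]1C[C@H](O)C2=C(CCC(=O)[C@]2(C)COC(=O)CCc2ccc(O)cc2)[C@]1(C)CCC1=CC(=O)OC1 | target

**Step count**

Total: 21 steps. Longest linear sequence: 20 steps (steps 1–14 and 16–21); step 15 is a one-step side branch.

**Steps most likely to fail**

1. Step 11 (Proposed new method). The enolate or the amide base may attack silicon, so that the tether is transferred or lost; alkylation may also occur through C10 or between molecules. In each case the C4 quaternary centre would not form cleanly. The fallback uses known chemistry, sets out from 14 and returns at 20. It keeps the same 1,3-relationship but uses a lactone as the tether and exchanges the roles of the two carbons on C4. Catalytic DBU in toluene equilibrates the C4 epimers of 14 and closes the only possible γ-lactone, the C4–H dihydro-lactone F1. LiN(i-Pr)2 followed by benzyl chloromethyl ether alkylates the lactone enolate to the C4-benzyloxymethyl dihydro-lactone F2; the ring fusion forces the lactone carbon syn and the new benzyloxymethyl group anti to O6. LiAlH4 opens the lactone to the hydroxymethyl diol F3, in which the hydroxymethyl carbon is C18 and the benzyloxymethyl carbon is C19. TsCl in pyridine gives the primary tosylate F4, and LiEt3BH reduces it to the C18-methyl benzyl ether F5. TBSOTf with 2,6-lutidine gives the C6 silyl ether F6, and lithium naphthalenide in THF at −25 °C removes the benzyl group to give 20.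

2. Step 9. The dissolving-metal stage may remove the methoxy group or the benzylic oxygen, or over-reduce the ring, and the 1,4-dihydro hydroxy acid may lactonise or re-aromatise while it is esterified. The fallback carries C19 as a tertiary amide, sets out from 11 and returns at 20. Pyrrolidine with AlMe3 in toluene opens the lactone to the aromatic hydroxy pyrrolidine amide F7, which cannot relactonise under neutral or basic conditions. Birch reduction of this 2-methoxybenzamide (K, t-BuOH, NH3/THF, −78 °C, then NH4Cl) gives the 1,4-dihydro hydroxy amide F8. Silylation with 15 and imidazole gives the (bromomethyl)dimethylsilyl ether F9, and the tethered alkylation of step 11, now through the amide enolate, gives the siloxane-bridged amide F10. Bu4NF in DMF gives the C18-methyl hydroxy amide F11 and TBSOTf gives its C6 silyl ether F12. LiH2NBH3 in THF reduces the hindered tertiary amide to the primary alcohol 20.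

3. Step 12. Fluoride may open only the Si–O bond and leave the neopentyl C18–Si bond intact, or the ester may be cleaved at 70 °C. The fallback replaces protodesilylation by oxidation and deoxygenation, sets out from 17 and returns at 18. Tamao–Fleming oxidation (KF, KHCO3, H2O2, THF/MeOH) gives the C18-hydroxy C6-hydroxy methyl ester F13. Phenyl chlorothionoformate in pyridine acylates the primary hydroxyl selectively to the O-phenyl thionocarbonate F14. Barton–McCombie reduction (Bu3SnH, AIBN, toluene, reflux) then gives 18.

**Further compounds**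

F1 | step 11 | C4–H dihydro-lactone (C19 carbonyl bonded to O6; 2,3- and 5,10-double bonds) | C[C@H]1C[C@@H]2OC(=O)[C@@H]3C(OC)=CCC(=C32)[C@]1(C)CC=C
F2 | step 11 | C4-benzyloxymethyl dihydro-lactone | C[C@H]1C[C@@H]2OC(=O)[C@]3(COCc4ccccc4)C(OC)=CCC(=C32)[C@]1(C)CC=C
F3 | step 11 | diol with C4 hydroxymethyl (syn to O6), C4 benzyloxymethyl and free C6 hydroxyl | C[C@H]1C[C@H](O)C2=C(CC=C(OC)[C@]2(CO)COCc2ccccc2)[C@]1(C)CC=C
F4 | step 11 | primary tosylate of F3 | C[C@H]1C[C@H](O)C2=C(CC=C(OC)[C@]2(COS(=O)(=O)c2ccc(C)cc2)COCc2ccccc2)[C@]1(C)CC=C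
F5 | step 11 | C18-methyl C19 benzyl ether with free C6 hydroxyl | C[C@H]1C[C@H](O)C2=C(CC=C(OC)[C@]2(C)COCc2ccccc2)[C@]1(C)CC=C
F6 | step 11 | C6 tert-butyldimethylsilyl ether of F5 | C[C@H]1C[C@H](O[Si](C)(C)C(C)(C)C)C2=C(CC=C(OC)[C@]2(C)COCc2ccccc2)[C@]1(C)CC=C
F7 | step 9 | aromatic C6-hydroxy C4 pyrrolidine amide | C[C@H]1C[C@H](O)c2c(C(=O)N3CCCC3)c(OC)ccc2[C@]1(C)CC=C
F8 | step 9 | 1,4-dihydro hydroxy pyrrolidine amide (C4 epimers) | C[C@H]1C[C@H](O)C2=C(CC=C(OC)C2C(=O)N2CCCC2)[C@]1(C)CC=C
F9 | step 9 | C6 (bromomethyl)dimethylsilyl ether of F8 | C[C@H]1C[C@H](O[Si](C)(C)CBr)C2=C(CC=C(OC)C2C(=O)N2CCCC2)[C@]1(C)CC=C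
F10 | step 9 | siloxane-bridged pyrrolidine amide with quaternary C4 | C[C@H]1C[C@@H]2O[Si](C)(C)C[C@]3(C(=O)N4CCCC4)C(OC)=CCC(=C32)[C@]1(C)CC=C
F11 | step 9 | C18-methyl pyrrolidine amide with free C6 hydroxyl | C[C@H]1C[C@H](O)C2=C(CC=C(OC)[C@]2(C)C(=O)N2CCCC2)[C@]1(C)CC=C
F12 | step 9 | C6 tert-butyldimethylsilyl ether of F11 | C[C@H]1C[C@H](O[Si](C)(C)C(C)(C)C)C2=C(CC=C(OC)[C@]2(C)C(=O)N2CCCC2)[C@]1(C)CC=C
F13 | step 12 | methyl ester with C18 hydroxyl and C6 hydroxyl | C[C@H]1C[C@H](O)C2=C(CC=C(OC)[C@]2(CO)C(=O)OC)[C@]1(C)CC=C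
F14 | step 12 | C18 O-phenyl thionocarbonate of F13 | C[C@H]1C[C@H](O)C2=C(CC=C(OC)[C@]2(COC(=S)Oc2ccccc2)C(=O)OC)[C@]1(C)CC=C
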